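(All runs are calculated for substances that don't exist; scatter was added.)

Watch the gain of target. I compare two rates in the theta run, each taken over its own stretch of time, and their ratio is a plain number that holds for those two stretches.

| flask | substrate | catalyst | time |
|---|---|---|---|
| theta | 0.120 M | 0.00600 M |  |
| alpha | 0.180 M | 0.00600 M |  |
| delta | 0.120 M | 0.00600 M | 66 h |

| theta run: time / h | theta run: [target] / M | alpha run: time / h | alpha run: [target] / M |
|---|---|---|---|
| 0.44 | 0.0027 | 0.44 | 0.0039 |
| 0.98 | 0.0066 | 0.98 | 0.0085 |
| 2.2 | 0.0134 | 2.2 | 0.0160 |
| 4.9 | 0.0259 | 4.9 | 0.0302 |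
| 11 | 0.0379 | 11 | 0.0450 |

(readings scatter by 4 × 10⁻⁴ M)

1. reaction order in [substrate] at the outset, round the charge of the theta run, defined at two percent of the substrate turned into target (one fixed amount of target, the same in the runs compared)
2. target in the delta run at 66 h, as a share of the substrate charged

- Overall: substrate -> target, with catalyst as catalyst.
- Constant volume, constant temperature.
- Bound and free are read together.
- An order is taken over about fifteen percent of the charge, up and down.

The early rate is c_target at 0.98 h over that time, 0.00673 M h⁻¹. The late rate is the gain from 4.9 h to 11 h, 0.00197 M h⁻¹. Their ratio, the late share ρ, is a reading of 0.292. If substrate went to target and nowhere else, 68.4% of the charge would remain in the theta run at 11 h, and ρ stands lower than that share. So I extrapolate no plateau from these runs: ρ shows that something else is at work, not what.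

The forecast gives an order of 0.65 (0.45 to 0.85) and 43% (36% to 62%), holding that “the catalyst is dying, or the product is strongly inhibiting it”.

The flask gives an order of 0.47 and 4.13%. The delta run, on the theta recipe, holds less target at 66 h than the 31.6% of the theta run at 11 h.

    catalyst + substrate ⇌ catalyst-substrate complex, settled at all times (10.80 L mol⁻¹)
    catalyst-substrate complex → target + catalyst (2.182 h⁻¹)
    target → decomposed product (0.04896 h⁻¹)
    2 substrate → homo dimer (0.5508 L mol⁻¹ h⁻¹)

Applied to the simulated early rates, ρ gives a gain from 4.9 h to 11 h of 0.00204 M h⁻¹ in the theta run and 0.00241 M h⁻¹ in the alpha run, while at 11 h decay of target takes 0.00186 M h⁻¹ and 0.00220 M h⁻¹.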